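The earlier runs and the new flask were computed from invented constants; scatter was added.

The ratio to watch in this flask is monomer in chains over chains begun, the number-average degree of polymerisation, and it has to pass 10 by 2.5 h.

the same everywhere: impurity 16 µM
- dusk: free monomer 10 mM; initiator 1.4 mol%; run made earlier
- noon: free monomer 10 mM; initiator 2.2 mol%; run made earlier
- summer: free monomer 20 mM; initiator 1 mol%; run made earlier
- flask: free monomer 10 mM; initiator 1 mol%; time 2.5 h

- dusk (time / h: monomer in chains / %, free monomer / %): 0.833: 3.4, 83.5; 1.50: 6.3, 70.1; 2.50: 11.2, 53.9; 3.00: 13.6, 47.1
- noon (time / h: monomer in chains / %, free monomer / %): 0.250: 1.0, 94.3; 0.500: 1.9, 89.7; 1.33: 7.1, 72.7; 3.00: 21.9, 40.5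
- summer (time / h: monomer in chains / %, free monomer / %): 0.250: 1.6, 94.7; 0.500: 1.8, 88.5; 1.33: 10.5, 68.5; 3.00: 28.8, 35.9

(scatter of a reading: 0.5 percentage points)

* whether the average number of monomer units in a chain (chains begun, living or dead) reaches 10 by 2.5 h (no / yes)
* average number of monomer units in a chain (chains begun, living or dead) at 2.5 h

- the average divides the monomer in chains by the number of chains begun, living and dead together
- the earlier runs do not show the number of chains; that part of a forecast is a guess

I call the initiator charge less the impurity the usable initiator, 84.0 µM, and I take it as the most chains this flask can begin. At 3.00 h, noon holds 1.61 times the monomer in chains of dusk, and its usable initiator is 1.65 times that of dusk, so I scale by usable initiator.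

Dusk has 124 µM usable and 11.2% in chains at 2.50 h, so when you come this flask should have 7.59% in chains, or 0.759 mM. Dividing by the usable initiator gives a floor of 9.03 for the length, and that is short of the target, so the flask needs fewer than 75.9 µM chains begun.

Noon gains 15 percentage points over its last 1.67 h, faster than its first 0.500 h, so I read chains as still being begun and expect yes.

The forecast says yes, with 10.5 (from 8 to 16), adding "Chains begun are a guess".

    free monomer + initiator → living end + monomer in chains (k = 0.00812 M⁻¹ s⁻¹)
    free monomer + living end → monomer in chains + living end, rate k2*[living end]*[free monomer] (k = 0.535 M⁻¹ s⁻¹)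
    initiator + impurity → spent initiator (k = 2140 M⁻¹ s⁻¹)
    free monomer → uncatalysed product (k = 5.04 × 10⁻⁵ s⁻¹)

The flask gives yes, with a length of 21.4, twice the forecast. At 2.50 h, living ends in this flask stand at 0.0364 mM, which is 43.3% of the usable initiator. In dusk, the same division of 11.2% in chains by its usable initiator gives a floor of 9.03 at 2.50 h.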